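**Assumption:** (S)-isophorol (≥98% ee) and 2-deoxy-L-ribose are taken as purchasable enantiopure materials. I am not certain that (S)-isophorol is a cheap catalogue item; if it is not, it would have to be made from isophorone by an asymmetric reduction or resolution outside this route.

## Retrosynthetic overview

1. β-Lactone last: lactonisation of the cis-β-hydroxy acid 17 by carboxyl activation (C–O stereocentre retained).
2. Cyclohexene ring (key step): intermolecular Diels–Alder of acrolein with semicyclic diene 12, anti to the allylic OBn; the CH₂O-bearing centre is then set by equilibration.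
3. Cyclopentene ring: ring-closing enyne metathesis of 1,6-enyne acid 11.
4. Enyne 11: trans-alkylation of a 2-deoxy-L-ribonolactone enolate with propargylic bromide 5, then Zn fragmentation (sugar C-4/C-5 become the vinyl group).
5. Quaternary centre: Eschenmoser–Claisen [3,3] on (S)-isophorol. Ring order: trimethylcyclohexane (bought) → cyclopentene → cyclohexene → β-lactone.

## Route

**Step 1**
Reactants: 1, (S)-3,5,5-trimethylcyclohex-2-en-1-ol
Product: 2, N,N-dimethyl-2-[(1S)-1,5,5-trimethylcyclohex-2-en-1-yl]acetamide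
Conditions: MeC(OMe)₂NMe₂ (3 equiv), xylenes, 140 °C
Reagents that add atoms: N,N-dimethylacetamide dimethyl acetal, CC(OC)(OC)N(C)C
Why: Eschenmoser–Claisen [3,3] rearrangement; the new C–C bond forms on the face that carried the C–O bond (suprafacial 1,3-chirality transfer), so the carbinol centre of 1 sets the quaternary centre.

**Step 2**
Reactants: 2
Product: 3, 2-[(1S)-1,5,5-trimethylcyclohex-2-en-1-yl]acetaldehyde
Conditions: Cp₂Zr(H)Cl, THF, rt
Reagents that add atoms: none
Why: Schwartz-reagent partial reduction of a tertiary amide stops at the aldehyde; the quaternary centre cannot epimerise.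

**Step 3**
Reactants: 3
Product: 4, 3-[(1R)-1,5,5-trimethylcyclohex-2-en-1-yl]prop-2-yn-1-ol (same geometry; descriptor changes by CIP priority only)
Conditions: KHMDS, PhNTf₂, THF, −78 °C; then LDA (3 equiv), −78 → 0 °C; then (CH₂O)n, 0 °C → rt
Reagents that add atoms: paraformaldehyde (formaldehyde), C=O
Why: enol triflate formation and elimination give the lithium acetylide, which is hydroxymethylated in the same pot; no stereocentre is involved.

**Step 4**
Reactants: 4
Product: 5, (3R)-3-(3-bromoprop-1-yn-1-yl)-3,5,5-trimethylcyclohex-1-ene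
Conditions: CBr₄, PPh₃, CH₂Cl₂, 0 °C
Reagents that add atoms: carbon tetrabromide, BrC(Br)(Br)Br
Why: Appel bromination of a primary propargylic alcohol.

**Step 5**
Reactants: 6, 2-deoxy-L-ribose
Product: 7, 2-deoxy-L-ribono-1,4-lactone, (4R,5S)-4-hydroxy-5-(hydroxymethyl)oxolan-2-one
Conditions: Br₂, BaCO₃, H₂O, rt
Reagents that add atoms: none
Why: bromine-water oxidation of the aldose lactol to the γ-lactone; both stereocentres untouched.

**Step 6**
Reactants: 7
Product: 8, (4R,5R)-4-hydroxy-5-(iodomethyl)oxolan-2-one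
Conditions: I₂, PPh₃, imidazole, THF, 0 °C → rt
Reagents that add atoms: iodine, II
Why: Appel iodination is selective for the primary hydroxyl.

**Step 7**
Reactants: 8
Product: 9, (4R,5R)-4-(benzyloxy)-5-(iodomethyl)oxolan-2-one
Conditions: BnOC(=NH)CCl₃, TfOH (cat.), CH₂Cl₂/cyclohexane, 0 °C → rt
Reagents that add atoms: benzyl 2,2,2-trichloroacetimidate, N=C(OCc1ccccc1)C(Cl)(Cl)Cl
Why: acid-catalysed O-benzylation avoids base-induced β-elimination of the β-hydroxy lactone.

**Step 8**
Reactants: 9; 5
Product: 10, (3R,4R,5R)-4-(benzyloxy)-5-(iodomethyl)-3-{3-[(1R)-1,5,5-trimethylcyclohex-2-en-1-yl]prop-2-yn-1-yl}oxolan-2-one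
Conditions: LiHMDS (1.05 equiv), THF, −78 °C; then 5 (1.2 equiv), DMPU, −78 → −40 °C
Reagents that add atoms: none
Why: lactone enolate alkylation; the bromide enters anti to the adjacent benzyloxy group (2,3-trans), which sets the future lactone α-carbon.

**Step 9**
Reactants: 10
Product: 11, (2R,3S)-3-(benzyloxy)-2-{3-[(1R)-1,5,5-trimethylcyclohex-2-en-1-yl]prop-2-yn-1-yl}pent-4-enoic acid
Conditions: activated Zn dust, THF/AcOH, 60 °C
Reagents that add atoms: none
Why: Vasella-type reductive fragmentation (zinc insertion, β-elimination of the lactone carboxylate) unveils the vinyl group and the acid; only the sacrificial sugar C-4 centre is lost.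

**Step 10**
Reactants: 11
Product: 12, (1R,2S)-2-(benzyloxy)-4-{1-[(1R)-1,5,5-trimethylcyclohex-2-en-1-yl]ethenyl}cyclopent-3-ene-1-carboxylic acid
Conditions: Grubbs II (10 mol %), ethylene (1 atm), toluene, 80 °C
Reagents that add atoms: none
Why: ring-closing enyne metathesis; under ethylene, Ru=CH₂ adds to the less hindered alkyne carbon, then closes onto the vinyl group. The acyclic anti relationship becomes cis OBn/CO₂H on the ring; no stereocentre is touched.

**Step 11**
Reactants: 12; 13, acrolein
Product: 14, (2R,3S,3aR,4RS)-3-(benzyloxy)-4-formyl-7-[(1R)-1,5,5-trimethylcyclohex-2-en-1-yl]-2,3,3a,4,5,6-hexahydro-1H-indene-2-carboxylic acid (mixture at C-4)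
Conditions: acrolein (10 equiv), BHT, toluene, 80–100 °C, sealed tube
Reagents that add atoms: none beyond reactant 13
Why: normal-demand Diels–Alder forms the cyclohexene with the tetrasubstituted alkene. "Ortho" orientation puts the formyl carbon next to the ring-fusion carbon, reinforced by the 2-tert-alkyl group. The dienophile adds anti to the allylic OBn and cis CO₂H, setting C-3a as R.

**Step 12**
Reactants: 14
Product: 15, (2R,3S,3aR,4S)-3-(benzyloxy)-4-(hydroxymethyl)-7-[(1R)-1,5,5-trimethylcyclohex-2-en-1-yl]-2,3,3a,4,5,6-hexahydro-1H-indene-2-carboxylic acid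
Conditions: DBU (2.2 equiv), CH₂Cl₂, rt; then NaBH₄, MeOH, 0 °C
Reagents that add atoms: none
Why: base epimerisation α to the aldehyde equilibrates C-4 to the pseudo-equatorial isomer (trans to the C-3a–C-3 bond), which is then fixed by reduction. I expect only about 4:1, so the minor alcohol is removed by chromatography; the carboxylate α-centre is not enolised.

**Step 13**
Reactants: 15
Product: 16, (2R,3S,3aR,4S)-3-(benzyloxy)-4-[(butanoyloxy)methyl]-7-[(1R)-1,5,5-trimethylcyclohex-2-en-1-yl]-2,3,3a,4,5,6-hexahydro-1H-indene-2-carboxylic acid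
Conditions: (PrCO)₂O, pyridine, DMAP (cat.), CH₂Cl₂, 0 °C → rt; then aq. NaHCO₃/THF
Reagents that add atoms: butyric anhydride, CCCC(=O)OC(=O)CCC
Why: acylation of the only free hydroxyl; the transient mixed anhydride at the acid is hydrolysed on work-up.

**Step 14**
Reactants: 16
Product: 17, (2R,3S,3aR,4S)-4-[(butanoyloxy)methyl]-3-hydroxy-7-[(1S)-1,3,3-trimethylcyclohexyl]-2,3,3a,4,5,6-hexahydro-1H-indene-2-carboxylic acid
Conditions: H₂ (1 atm), 10% Pd/C, EtOAc, rt
Reagents that add atoms: none
Why: one hydrogenation saturates the disubstituted cyclohexene and cleaves the benzyl ether; the hindered tetrasubstituted alkene and the butyrate survive, and no stereocentre changes.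

**Step 15**
Reactants: 17
Product: 18, target
Conditions: BOPCl, Et₃N, CH₂Cl₂, 0 °C → rt
Reagents that add atoms: none
Why: β-lactonisation of a cis-β-hydroxy acid by carboxyl activation; the C–O stereocentre is retained and the cis-fused lactone is the only one possible.

## Compound list

1 | (S)-3,5,5-trimethylcyclohex-2-en-1-ol ((S)-isophorol) | CC1=C[C@@H](O)CC(C)(C)C1 | starting material
2 | N,N-dimethyl-2-[(1S)-1,5,5-trimethylcyclohex-2-en-1-yl]acetamide | CN(C)C(=O)C[C@@]1(C)C=CCC(C)(C)C1 | intermediate
3 | 2-[(1S)-1,5,5-trimethylcyclohex-2-en-1-yl]acetaldehyde | O=CC[C@@]1(C)C=CCC(C)(C)C1 | intermediate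
4 | 3-[(1R)-1,5,5-trimethylcyclohex-2-en-1-yl]prop-2-yn-1-ol | OCC#C[C@@]1(C)C=CCC(C)(C)C1 | intermediate
5 | (3R)-3-(3-bromoprop-1-yn-1-yl)-3,5,5-trimethylcyclohex-1-ene | BrCC#C[C@@]1(C)C=CCC(C)(C)C1 | intermediate
6 | 2-deoxy-L-ribose, (3R,4S)-3,4,5-trihydroxypentanal | O=CC[C@@H](O)[C@@H](O)CO | starting material
7 | 2-deoxy-L-ribono-1,4-lactone | O=C1C[C@@H](O)[C@H](CO)O1 | intermediate
8 | (4R,5R)-4-hydroxy-5-(iodomethyl)oxolan-2-one | O=C1C[C@@H](O)[C@H](CI)O1 | intermediate
9 | (4R,5R)-4-(benzyloxy)-5-(iodomethyl)oxolan-2-one | O=C1C[C@@H](OCc2ccccc2)[C@H](CI)O1 | intermediate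
10 | (3R,4R,5R)-alkylated iodolactone | O=C1[C@H](CC#C[C@@]2(C)C=CCC(C)(C)C2)[C@@H](OCc3ccccc3)[C@H](CI)O1 | intermediate
11 | (2R,3S)-enyne acid | OC(=O)[C@H](CC#C[C@@]1(C)C=CCC(C)(C)C1)[C@@H](OCc1ccccc1)C=C | intermediate
12 | (1R,2S)-cyclopentenyl diene acid | C=C([C@@]1(C)C=CCC(C)(C)C1)C2=C[C@H](OCc3ccccc3)[C@H](C(=O)O)C2 | intermediate
13 | acrolein | C=CC=O | starting material
14 | Diels–Alder aldehyde (C-4 epimers) | O=CC1CCC([C@@]2(C)C=CCC(C)(C)C2)=C3C[C@@H](C(=O)O)[C@@H](OCc4ccccc4)[C@@H]31 | intermediate
15 | (2R,3S,3aR,4S)-primary alcohol | OC[C@H]1CCC([C@@]2(C)C=CCC(C)(C)C2)=C3C[C@@H](C(=O)O)[C@@H](OCc4ccccc4)[C@@H]31 | intermediate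
16 | butyrate benzyl ether acid | CCCC(=O)OC[C@H]1CCC([C@@]2(C)C=CCC(C)(C)C2)=C3C[C@@H](C(=O)O)[C@@H](OCc4ccccc4)[C@@H]31 | intermediate
17 | cis-β-hydroxy acid | CCCC(=O)OC[C@H]1CCC([C@@]2(C)CCCC(C)(C)C2)=C3C[C@@H](C(=O)O)[C@@H](O)[C@@H]31 | intermediate
18 | target | CCCC(=O)OC[C@H]1CCC([C@@]2(C)CCCC(C)(C)C2)=C2C[C@H]3C(=O)O[C@H]3[C@@H]21 | target

## Step count and risks

Total: 15 steps. Longest linear sequence: 12 steps (1 → 2 → 3 → 4 → 5 → 10 → 11 → 12 → 14 → 15 → 16 → 17 → 18).

Steps most likely to fail:

1. **Step 10, enyne metathesis onto a tert-alkyl alkyne.** Fallback: drop metathesis. Add the enolate of 9 in Michael fashion to the corresponding tert-alkyl vinyl ketone, open with Zn, cleave the vinyl group to the aldehyde, close the cyclopentenyl ketone by intramolecular aldol condensation, and methylenate (Tebbe) to the same diene.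
2. **Steps 11/12, Diels–Alder on a hindered 2,3-disubstituted diene with only modest thermodynamic control at C-4.** Fallback: use methyl propiolate as dienophile, which removes the endo/exo question. Then set C-4 kinetically by conjugate reduction (Stryker's reagent) with protonation from the face opposite the cyclopentane substituents, and reduce the ester with LiBH₄.
3. **Step 1, Claisen forming a quaternary centre syn to an axial methyl, with competing elimination of isophorol.** Fallback: Still–Wittig [2,3] rearrangement of the stannylmethyl ether of 1 at −78 °C (same 1,3-chirality transfer), then oxidation to the aldehyde and Corey–Fuchs homologation with formaldehyde trapping to reach 4.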